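The route rests on one disconnection: the C5–C6 bond of ring A (C1, C8, C7, C6, C5, C9). The key step exploits the fact that C5 lies between the C4 and C9 carbonyls while C6 is the CH2 terminus of a 1,1-disubstituted C7=C6 alkene held on C1 through C8. One-electron oxidation of the C5 enol, 6-endo radical closure onto C6 and exo hydrogen transfer to C7 build ring A on ring B (C1–C5, C9) and set C5 and C7 in one operation. The precursor is a dearomatised 3-aroylphloroglucinol, quaternary at C1 (hydroxyisopentyl chain plus the C8–C7=C6 unit), with a crotonate arm at C5.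

Key step: step 12

Remark: core atoms carry the bicyclic numbering C1–C9 throughout, enols are drawn as one tautomer, TBS = tert-butyldimethylsilyl, and the dearomatised compounds 17, 18, 20 and 21, which can move the C1 substituent to C5 by a [3,3] shift, are assumed to survive at or below 20 °C and are used without storage.

Step 1
Reactants: 1 triethyl phosphonoacetate; 2 prenyl bromide (1-bromo-3-methylbut-2-ene)
Product: 3 ethyl 2-(diethoxyphosphoryl)-5-methylhex-4-enoate (racemic)
Conditions: NaH (1.0 equiv), THF, 0 °C; then 2 (0.9 equiv), 0 → 20 °C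
Reagents that add atoms: none
Why: SN2 C-alkylation of the sodium phosphonoacetate carbanion at the primary allylic bromide, with the bromide limiting to suppress dialkylation; the stereocentre formed is destroyed in step 2.

Step 2
Reactants: 3
Product: 4 ethyl 5-methyl-2-(propan-2-ylidene)hex-4-enoate
Conditions: NaH, DME, 0 °C; acetone (5 equiv), 60 °C
Reagents that add atoms: acetone, CC(C)=O
Why: Horner–Wadsworth–Emmons olefination of the α-substituted phosphonate with the unhindered ketone gives the tetrasubstituted enoate, which has no E/Z isomers because the β-carbon carries two methyl groups.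

Step 3
Reactants: 4
Product: 6 5-methyl-2-(propan-2-ylidene)hex-4-en-1-ol, via aldehyde 5 (not isolated)
Conditions: i-Bu2AlH (2.5 equiv), CH2Cl2, −78 → 0 °C; aq. potassium sodium tartrate
Reagents that add atoms: none
Why: 1,2-reduction of the conjugated ester by the aluminium hydride through the aldehyde, without conjugate reduction of the tetrasubstituted alkene.

Step 4
Reactants: 7 phloroglucinol; 8 acrylic acid
Product: 10 5,7-dihydroxychroman-2-one, via 3-(2,4,6-trihydroxyphenyl)propanoic acid 9 (not isolated)
Conditions: Amberlyst-15 (sulfonic acid resin), toluene, 110 °C, azeotropic removal of water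
Reagents that add atoms: none
Why: acid-catalysed Friedel–Crafts-type conjugate hydroarylation of acrylic acid by the electron-rich arene followed by lactonisation, giving one product because the three ring CH positions are equivalent.

Step 5
Reactants: 10; 11 3,4-dihydroxybenzoic acid
Product: 12 6-(3,4-dihydroxybenzoyl)-5,7-dihydroxychroman-2-one
Conditions: P2O5/MeSO3H (1:10 w/w), 70 °C
Reagents that add atoms: none
Why: Friedel–Crafts acylation of the phloroglucinol-type ring, expected between the two free hydroxyls where the ketone gains two hydrogen bonds; the isomer acylated beside the ring oxygen, if formed, converges on 14 in step 6.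

Step 6
Reactants: 12
Product: 14 (3,4-dihydroxyphenyl)[2,4,6-trihydroxy-3-(3-hydroxy-3-methylbutyl)phenyl]methanone, via methyl ketone 13 (not isolated)
Conditions: MeMgBr (9 equiv), THF, −20 → 20 °C; aq. NH4Cl
Reagents that add atoms: methylmagnesium bromide, C[Mg]Br
Why: double Grignard addition to the aryl lactone through the methyl ketone gives the tertiary alcohol, while the diaryl ketone, flanked by two magnesium phenoxides and so a cross-conjugated vinylogous carboxylate, should not be attacked.

Step 7
Reactants: 14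
Product: 15 [3,4-bis(TBSO)phenyl][4,6-bis(TBSO)-2-hydroxy-3-(3-hydroxy-3-methylbutyl)phenyl]methanone
Conditions: TBSCl (4.1 equiv), imidazole (9 equiv), DMF, 0 °C
Reagents that add atoms: tert-butyldimethylsilyl chloride, CC(C)(C)[Si](C)(C)Cl
Why: silylation of the four accessible phenols; the hydroxyl between the alkyl chain and the ketone is the most hindered and becomes the only hydrogen-bond donor to the carbonyl once its ortho twin is capped, so it and the tertiary alcohol stay free and the oxygen next to C1 is singled out.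

Step 8
Reactants: 15; 6
Product: 16 [3,4-bis(TBSO)phenyl][4,6-bis(TBSO)-3-(3-hydroxy-3-methylbutyl)-2-{[5-methyl-2-(propan-2-ylidene)hex-4-en-1-yl]oxy}phenyl]methanone
Conditions: PPh3, diisopropyl azodicarboxylate, THF, 0 → 20 °C
Reagents that add atoms: none
Why: Mitsunobu etherification of the acidic chelated phenol by SN2 displacement at the primary allylic carbinol carbon, under neutral conditions that spare the aryl silyl ethers and the tertiary alcohol.

Step 9
Reactants: 16
Product: 18 racemic 2-[3,4-bis(TBSO)benzoyl]-3,5-dihydroxy-6-(2,6-dimethyl-3-methylidenehept-5-en-2-yl)-6-(3-hydroxy-3-methylbutyl)cyclohexa-2,4-dien-1-one, via bis-silyl dienol ether 17 (not isolated)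
Conditions: Eu(fod)3 (0.2 equiv), CHCl3, 20 °C, not heated; then AcOH/THF/H2O (3:1:1), 20 °C
Reagents that add atoms: none
Why: chelation-assisted aromatic Claisen rearrangement from the ether oxygen, whose only ortho carbons are C1 and the aroyl-bearing C3, so the allyl unit arrives inverted on C1 and creates the quaternary centre as a racemate (resolved in step 11), after which aqueous acetic acid hydrolyses the two vinylogous silyl esters and leaves the aryl silyl ethers.

Step 10
Reactants: 18; 19 methyl (E)-4-bromobut-2-enoate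
Product: 20 racemic 2-[3,4-bis(TBSO)benzoyl]-3,5-dihydroxy-4-[(E)-4-methoxy-4-oxobut-2-en-1-yl]-6-(2,6-dimethyl-3-methylidenehept-5-en-2-yl)-6-(3-hydroxy-3-methylbutyl)cyclohexa-2,4-dien-1-one
Conditions: Pd(PPh3)4 (5 mol%), Et3N (1.2 equiv), THF, 0 → 20 °C
Reagents that add atoms: none
Why: Tsuji–Trost allylation in which C5, the only unsubstituted nucleophilic carbon of the enolate, attacks the ester-bearing π-allyl palladium complex at the terminus remote from the ester to give the E-enoate, any O-allyl isomer being re-ionised by zerovalent palladium and returned to the C-allyl product.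

Step 11
Reactants: 20
Product: 21 (6R)-enantiomer of 20, the cyclisation precursor
Conditions: preparative SFC, amylose tris(3,5-dimethylphenylcarbamate) phase, CO2/MeOH with 0.1% HCO2H, 15 °C
Reagents that add atoms: none
Why: resolution of the racemate by chromatography on a chiral stationary phase fixes C1, the absolute configuration to be assigned by circular dichroism against calculation and confirmed by correlation with the target.

Step 12
Reactants: 21
Product: 22 methyl (E)-4-[(1R,5R,7R)-3-[3,4-bis(TBSO)benzoyl]-4-hydroxy-1-(3-hydroxy-3-methylbutyl)-8,8-dimethyl-7-(3-methylbut-2-en-1-yl)-2,9-dioxobicyclo[3.3.1]non-3-en-5-yl]but-2-enoate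
Conditions: 9-mesityl-3,6-di-tert-butyl-10-phenylacridinium tetrafluoroborate (2.5 mol%), 2,4,6-triisopropylbenzenethiol (20 mol%), 2,6-lutidine (20 mol%), degassed ClCH2CH2Cl, 450 nm LEDs, 15 °C
Reagents that add atoms: none
Why: The excited acridinium oxidises the enolate of 21 to a radical delocalised over C5, C3 and the oxygens; C5 adds to C6, the C7 radical takes hydrogen from the thiol, and the thiyl radical is reduced by the acridine radical and reprotonated, so the step is a redox-neutral isomerisation. The closest known reaction type is the Mn(OAc)3-type oxidative cyclisation of cyclic 1,3-dicarbonyl radicals onto 1,1-disubstituted alkenes, ended here by thiol hydrogen-atom transfer as in photocatalytic hydroalkylations of alkenes. Ring A (C1, C8, C7, C6, C5, C9) closes 6-endo-trig because the C9 carbonyl lies inside the forming ring and attack at the CH2 terminus gives a tertiary radical, whereas 5-exo attack at C7 would join two fully substituted carbons. C5 is set by C1, since the C8 tether reaches C5 only on the ring face it occupies, and C7 is set by hydrogen delivery to the exo face, the endo face being covered by the C2–C3–C4 bridge, which leaves the prenyl group endo. The step needs closure at C5 and not at C3 (C3 carries the aroyl group and would become a carbon with three acyl substituents), oxidation of the enolate and not of the alkenes (the anion is far easier to oxidise), and no [3,3] shift of 21 (low temperature); the hindered thiol limits conjugate addition to the enoate, which offers the C5 radical no 5-exo pathway.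

Step 13
Reactants: 22
Product: 23 methyl (3S)-3-{[(1R,5R,7R)-3-[3,4-bis(TBSO)benzoyl]-4-hydroxy-1-(3-hydroxy-3-methylbutyl)-8,8-dimethyl-7-(3-methylbut-2-en-1-yl)-2,9-dioxobicyclo[3.3.1]non-3-en-5-yl]methyl}-4-methylpent-4-enoate
Conditions: [RhCl(C2H4)2]2 (3 mol%), 2,5-diphenylbicyclo[2.2.2]octa-2,5-diene (6.5 mol%, antipode giving 23), potassium isopropenyltrifluoroborate (3 equiv), Et3N (1.5 equiv), dioxane/H2O (10:1), 50 °C
Reagents that add atoms: potassium isopropenyltrifluoroborate, C=C(C)[B-](F)(F)F.[K+]
Why: rhodium-catalysed asymmetric conjugate addition (Hayashi–Miyaura reaction) to the E-enoate, in which the chiral diene, the only diene on monovalent rhodium because the ethylene complex is the precursor, is chosen as the enantiomer that delivers isopropenyl to the Si face of the β-carbon and so sets the side-chain centre as S (the later R centre of the lavandulyl group) under catalyst control.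

Step 14
Reactants: 23
Product: 24 (3S)-3-{[(1R,5R,7R)-3-[3,4-bis(TBSO)benzoyl]-4-hydroxy-1-(3-hydroxy-3-methylbutyl)-8,8-dimethyl-7-(3-methylbut-2-en-1-yl)-2,9-dioxobicyclo[3.3.1]non-3-en-5-yl]methyl}-4-methylpent-4-enal
Conditions: i-Bu2AlH (3.3 equiv), CH2Cl2, −78 °C; MeOH, then aq. potassium sodium tartrate
Reagents that add atoms: none
Why: partial reduction of the methyl ester to the aldehyde through the aluminium hemiacetal that persists at −78 °C, the first two equivalents being consumed by the enol and the tertiary alcohol so that the triketone is masked as its aluminium enolate, while the C9 ketone is shielded by its two quaternary neighbours.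

Step 15
Reactants: 24
Product: 25 (1R,5R,7R)-3-[3,4-bis(TBSO)benzoyl]-4-hydroxy-1-(3-hydroxy-3-methylbutyl)-8,8-dimethyl-7-(3-methylbut-2-en-1-yl)-5-[(2R)-5-methyl-2-(prop-1-en-2-yl)hex-4-en-1-yl]bicyclo[3.3.1]non-3-ene-2,9-dione
Conditions: isopropyltriphenylphosphonium iodide (4 equiv), KN(SiMe3)2 (3.9 equiv), THF, −78 → 0 °C
Reagents that add atoms: isopropyltriphenylphosphonium iodide, CC(C)[P+](c1ccccc1)(c1ccccc1)c1ccccc1.[I-]
Why: Wittig olefination of the aldehyde with isopropylidenetriphenylphosphorane gives the prenyl alkene without E/Z issue, the excess ylide deprotonating the enol and the alcohol, whose enolate and the hindered C9 ketone should not react; the side-chain centre is untouched and becomes R only by change of priorities.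

Step 16
Reactants: 25
Product: 26 (1R,5R,7R)-3-(3,4-dihydroxybenzoyl)-4-hydroxy-1-(3-hydroxy-3-methylbutyl)-8,8-dimethyl-7-(3-methylbut-2-en-1-yl)-5-[(2R)-5-methyl-2-(prop-1-en-2-yl)hex-4-en-1-yl]bicyclo[3.3.1]non-3-ene-2,9-dione (CNP0148616.1)
Conditions: Bu4NF (2.5 equiv), AcOH (2.5 equiv), THF, 0 °C, argon
Reagents that add atoms: none
Why: fluoride-mediated desilylation of the two aryl silyl ethers, buffered with acetic acid so that the catechol and the enolised triketone are not exposed to base and air, with no stereocentre affected.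

Compound list
1 | triethyl phosphonoacetate | CCOC(=O)CP(=O)(OCC)OCC | starting material
2 | prenyl bromide | CC(C)=CCBr | starting material
3 | ethyl 2-(diethoxyphosphoryl)-5-methylhex-4-enoate (racemic) | CCOC(=O)C(CC=C(C)C)P(=O)(OCC)OCC | intermediate
4 | ethyl 5-methyl-2-(propan-2-ylidene)hex-4-enoate | CCOC(=O)C(CC=C(C)C)=C(C)C | intermediate
5 | 5-methyl-2-(propan-2-ylidene)hex-4-enal | O=CC(CC=C(C)C)=C(C)C | intermediate
6 | 5-methyl-2-(propan-2-ylidene)hex-4-en-1-ol | OCC(CC=C(C)C)=C(C)C | intermediate
7 | phloroglucinol | Oc1cc(O)cc(O)c1 | starting material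
8 | acrylic acid | C=CC(=O)O | starting material
9 | 3-(2,4,6-trihydroxyphenyl)propanoic acid | O=C(O)CCc1c(O)cc(O)cc1O | intermediate
10 | 5,7-dihydroxychroman-2-one | O=C1CCc2c(O)cc(O)cc2O1 | intermediate
11 | 3,4-dihydroxybenzoic acid | O=C(O)c1ccc(O)c(O)c1 | starting material
12 | 6-(3,4-dihydroxybenzoyl)-5,7-dihydroxychroman-2-one | O=C1CCc2c(O)c(C(=O)c3ccc(O)c(O)c3)c(O)cc2O1 | intermediate
13 | 4-[3-(3,4-dihydroxybenzoyl)-2,4,6-trihydroxyphenyl]butan-2-one | CC(=O)CCc1c(O)cc(O)c(C(=O)c2ccc(O)c(O)c2)c1O | intermediate
14 | (3,4-dihydroxyphenyl)[2,4,6-trihydroxy-3-(3-hydroxy-3-methylbutyl)phenyl]methanone | CC(C)(O)CCc1c(O)cc(O)c(C(=O)c2ccc(O)c(O)c2)c1O | intermediate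
15 | [3,4-bis(TBSO)phenyl][4,6-bis(TBSO)-2-hydroxy-3-(3-hydroxy-3-methylbutyl)phenyl]methanone | CC(C)(O)CCc1c(O[Si](C)(C)C(C)(C)C)cc(O[Si](C)(C)C(C)(C)C)c(C(=O)c2ccc(O[Si](C)(C)C(C)(C)C)c(O[Si](C)(C)C(C)(C)C)c2)c1O | intermediate
16 | allyl aryl ether of 15 with alcohol 6 | CC(C)(O)CCc1c(O[Si](C)(C)C(C)(C)C)cc(O[Si](C)(C)C(C)(C)C)c(C(=O)c2ccc(O[Si](C)(C)C(C)(C)C)c(O[Si](C)(C)C(C)(C)C)c2)c1OCC(CC=C(C)C)=C(C)C | intermediate
17 | racemic bis-silyl dienol ether (3,5-bis-TBS ether of 18) | C=C(CC=C(C)C)C(C)(C)C1(CCC(C)(C)O)C(=O)C(C(=O)c2ccc(O[Si](C)(C)C(C)(C)C)c(O[Si](C)(C)C(C)(C)C)c2)=C(O[Si](C)(C)C(C)(C)C)C=C1O[Si](C)(C)C(C)(C)C | intermediate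
18 | racemic 2-[3,4-bis(TBSO)benzoyl]-3,5-dihydroxy-6-(2,6-dimethyl-3-methylidenehept-5-en-2-yl)-6-(3-hydroxy-3-methylbutyl)cyclohexa-2,4-dien-1-one | C=C(CC=C(C)C)C(C)(C)C1(CCC(C)(C)O)C(=O)C(C(=O)c2ccc(O[Si](C)(C)C(C)(C)C)c(O[Si](C)(C)C(C)(C)C)c2)=C(O)C=C1O | intermediate
19 | methyl (E)-4-bromobut-2-enoate | COC(=O)/C=C/CBr | starting material
20 | racemic 4-[(E)-4-methoxy-4-oxobut-2-en-1-yl] derivative of 18 | C=C(CC=C(C)C)C(C)(C)C1(CCC(C)(C)O)C(=O)C(C(=O)c2ccc(O[Si](C)(C)C(C)(C)C)c(O[Si](C)(C)C(C)(C)C)c2)=C(O)C(C/C=C/C(=O)OC)=C1O | intermediate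
21 | (6R)-enantiomer of 20, cyclisation precursor | C=C(CC=C(C)C)C(C)(C)[C@@]1(CCC(C)(C)O)C(=O)C(C(=O)c2ccc(O[Si](C)(C)C(C)(C)C)c(O[Si](C)(C)C(C)(C)C)c2)=C(O)C(C/C=C/C(=O)OC)=C1O | intermediate
22 | (1R,5R,7R)-bicyclic core with 7-endo prenyl group and C5 crotonate arm | COC(=O)/C=C/C[C@@]12C[C@@H](CC=C(C)C)C(C)(C)[C@@](CCC(C)(C)O)(C(=O)C(C(=O)c3ccc(O[Si](C)(C)C(C)(C)C)c(O[Si](C)(C)C(C)(C)C)c3)=C1O)C2=O | intermediate
23 | (3S)-isopropenyl ester from conjugate addition | C=C(C)[C@H](CC(=O)OC)C[C@@]12C[C@@H](CC=C(C)C)C(C)(C)[C@@](CCC(C)(C)O)(C(=O)C(C(=O)c3ccc(O[Si](C)(C)C(C)(C)C)c(O[Si](C)(C)C(C)(C)C)c3)=C1O)C2=O | intermediate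
24 | (3S)-aldehyde | C=C(C)[C@H](CC=O)C[C@@]12C[C@@H](CC=C(C)C)C(C)(C)[C@@](CCC(C)(C)O)(C(=O)C(C(=O)c3ccc(O[Si](C)(C)C(C)(C)C)c(O[Si](C)(C)C(C)(C)C)c3)=C1O)C2=O | intermediate
25 | bis-TBS ether of the target | C=C(C)[C@H](CC=C(C)C)C[C@@]12C[C@@H](CC=C(C)C)C(C)(C)[C@@](CCC(C)(C)O)(C(=O)C(C(=O)c3ccc(O[Si](C)(C)C(C)(C)C)c(O[Si](C)(C)C(C)(C)C)c3)=C1O)C2=O | intermediate
26 | CNP0148616.1 | C=C(C)[C@H](CC=C(C)C)C[C@@]12C[C@@H](CC=C(C)C)C(C)(C)[C@@](CCC(C)(C)O)(C(=O)C(C(=O)c3ccc(O)c(O)c3)=C1O)C2=O | target

Total step count: 16. Longest linear sequence: 13 steps (7 to 26, steps 4–16).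

Steps most likely to fail

Step 12. The delocalised radical may close at C3 instead of C5, the thiol may return hydrogen to the C5 radical before it cyclises, the excited acridinium may oxidise the trisubstituted alkenes, the skipped diene may isomerise through thiyl-radical hydrogen abstraction, or 21 may undergo its [3,3] shift faster than it is consumed. The fallback sets out from 21 and comes back at 22. N-Bromosuccinimide in CH2Cl2 at −40 °C brominates the C5 enol to the C5-bromo triketone F1, which has no C5=C9 double bond and so can no longer undergo the [3,3] shift. Slow addition of (Me3Si)3SiH with Et3B/air in toluene at 0 °C then generates the same C5 radical by bromine abstraction (the classical reductive cyclisation of an α-halo-1,3-dicarbonyl compound), and the silane reduces the C7 radical from the exo face to give 22.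

Step 9. The rearranged dienone may shift on by a second [3,3] step to C5 and rearomatise, or the chelated ether may ionise to an allyl cation and a phenoxide and lose the inverted connectivity. The fallback sets out from 15 and comes back at 18. N-Bromosuccinimide brominates the one free position of the silylated phloroglucinol ring to give the bromophenol F2, and Mitsunobu etherification with 6 gives the bromo ether F3. The Eu(fod)3-promoted shift gives the bis-silyl bromodienone F4, in which a second shift to C5 would have to build a bromine-bearing quaternary carbon and could not end in rearomatisation. Aqueous acetic acid gives the bromodienone F5, and zinc dust in AcOH/THF at 0 °C removes the bromine of this α-bromo-1,3-diketone to give 18.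

Step 13. The chelating triketonate may sequester rhodium, insertion at the β-carbon next to the quaternary C5 may be slow enough for protodeboronation to win, or the catalyst may be mismatched with the core and give poor facial selectivity. The fallback sets out from 22 and comes back at 23. After deprotonation of the enol and the alcohol by the first equivalents of reagent, isopropenylmagnesium bromide with CuBr·SMe2 and Me3SiCl in THF at −78 °C adds to the enoate as a stoichiometric organocopper reagent without catalyst control. This gives 23 together with its side-chain epimer F6, from which 23 is separated by preparative HPLC.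

Further compounds
F1 | step 12 | C5-bromo triketone from 21 (mixture of C5 epimers) | C=C(CC=C(C)C)C(C)(C)[C@@]1(CCC(C)(C)O)C(=O)C(C(=O)c2ccc(O[Si](C)(C)C(C)(C)C)c(O[Si](C)(C)C(C)(C)C)c2)=C(O)C(Br)(C/C=C/C(=O)OC)C1=O
F2 | step 9 | 5-bromo derivative of phenol 15 | CC(C)(O)CCc1c(O[Si](C)(C)C(C)(C)C)c(Br)c(O[Si](C)(C)C(C)(C)C)c(C(=O)c2ccc(O[Si](C)(C)C(C)(C)C)c(O[Si](C)(C)C(C)(C)C)c2)c1O
F3 | step 9 | 5-bromo derivative of ether 16 | CC(C)(O)CCc1c(O[Si](C)(C)C(C)(C)C)c(Br)c(O[Si](C)(C)C(C)(C)C)c(C(=O)c2ccc(O[Si](C)(C)C(C)(C)C)c(O[Si](C)(C)C(C)(C)C)c2)c1OCC(CC=C(C)C)=C(C)C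
F4 | step 9 | racemic 4-bromo derivative of bis-silyl dienol ether 17 | C=C(CC=C(C)C)C(C)(C)C1(CCC(C)(C)O)C(=O)C(C(=O)c2ccc(O[Si](C)(C)C(C)(C)C)c(O[Si](C)(C)C(C)(C)C)c2)=C(O[Si](C)(C)C(C)(C)C)C(Br)=C1O[Si](C)(C)C(C)(C)C
F5 | step 9 | racemic 4-bromo derivative of dienone 18 | C=C(CC=C(C)C)C(C)(C)C1(CCC(C)(C)O)C(=O)C(C(=O)c2ccc(O[Si](C)(C)C(C)(C)C)c(O[Si](C)(C)C(C)(C)C)c2)=C(O)C(Br)=C1O
F6 | step 13 | (3R)-epimer of ester 23 | C=C(C)[C@@H](CC(=O)OC)C[C@@]12C[C@@H](CC=C(C)C)C(C)(C)[C@@](CCC(C)(C)O)(C(=O)C(C(=O)c3ccc(O[Si](C)(C)C(C)(C)C)c(O[Si](C)(C)C(C)(C)C)c3)=C1O)C2=O
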